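**Retrosynthetic overview**
1. Target 30 ⇐ desilylation of 29 ⇐ Mitsunobu esterification (inversion at C8) of macrocyclic alcohol 22 with acid 28.
2. Key disconnection C7–C8: one intramolecular CrCl2 allylation of bromomethyl-butenolide aldehyde 20 forms the ten-membered ring and the α-methylene lactone of 22 (C7 acts as a homoenolate-type nucleophile toward the C8 aldehyde).
3. Ring order: butenolide first (ring-closing metathesis of ester 19), ten-membered carbocycle second (key step).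
4. C5–C6 by Brown syn-alkoxyallylboration of Z-enal 11; the Z alkene by hydroxyl-directed trans-hydroalumination/iodination of alkyne 7, then formylation.
5. C1–C2 and C10 by Paterson aldol of ketone 4 with ynal 3, then chelation-controlled MeMgBr addition.

Assumption: atom labels C1–C15 in the text follow germacranolide numbering of the target (C2 free secondary carbinol, C5 ring acetate carbon, C6 lactone O-carbon, C7, C8 ester carbon, C10 methyl carbinol, C11–C13 methylene lactone, C15 acetoxymethyl); the SMILES is read as 2R,5S,6S,7R,8R,10S with Z ring and Z side-chain alkenes.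

**Step 1**
Reactants: 1 tert-butyldimethyl(prop-2-yn-1-yloxy)silane
Product: 3 4-[(tert-butyldimethylsilyl)oxy]but-2-ynal, via lithium acetylide 2 (not isolated)
Conditions: n-BuLi, THF, −78 °C; DMF, −78 to 0 °C; inverse quench into aq. KH2PO4
Reagents that add atoms: N,N-dimethylformamide, CN(C)C=O
Why: Formylation of a lithium acetylide with DMF; the buffered inverse quench keeps the released dimethylamine from adding to the ynal.

**Step 2**
Reactants: 4 4,4-dimethoxybutan-2-one; 3 4-[(tert-butyldimethylsilyl)oxy]but-2-ynal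
Product: 6 (5R)-8-[(tert-butyldimethylsilyl)oxy]-5-hydroxy-1,1-dimethoxyoct-6-yn-3-one, via boron enolate 5 (not isolated)
Conditions: (−)-Ipc2BCl (from (+)-α-pinene), Et3N, Et2O, 0 °C; 3, −78 to −20 °C; H2O2, MeOH, pH 7 buffer
Reagents that add atoms: none
Why: Paterson boron aldol, in which Ipc2BCl/Et3N enolises the less hindered methyl side of 4 and the Ipc ligands direct addition to the Re face of the ynal, setting C2 as R (the sense of induction is assigned from the methyl-ketone precedent and the ee is expected to be moderate to good).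

**Step 3**
Reactants: 6 (5R)-8-[(tert-butyldimethylsilyl)oxy]-5-hydroxy-1,1-dimethoxyoct-6-yn-3-one
Product: 7 (3S,5R)-8-[(tert-butyldimethylsilyl)oxy]-1,1-dimethoxy-3-methyloct-6-yne-3,5-diol
Conditions: MeMgBr (3 equiv), CH2Cl2/Et2O, −78 °C; aq. NH4Cl
Reagents that add atoms: methylmagnesium bromide, C[Mg]Br
Why: Chelation-controlled Grignard addition, in which the magnesium alkoxide of the β-hydroxy ketone forms a six-membered chelate and methyl adds axially to give the 1,3-syn diol, setting C10 as S.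

**Step 4**
Reactants: 7 (3S,5R)-8-[(tert-butyldimethylsilyl)oxy]-1,1-dimethoxy-3-methyloct-6-yne-3,5-diol
Product: 9 (3S,5R,6Z)-8-[(tert-butyldimethylsilyl)oxy]-7-iodo-1,1-dimethoxy-3-methyloct-6-ene-3,5-diol, via alkenylaluminate 8 (not isolated)
Conditions: NaAlH2(OCH2CH2OMe)2, THF, 0 °C to rt; I2, −78 °C; aq. potassium sodium tartrate
Reagents that add atoms: iodine, II
Why: Hydroxyl-directed trans-hydroalumination of a propargylic alcohol, in which the C2 alkoxide delivers hydride to C3 and aluminium sits on C4 in a five-membered ring, followed by iodinolysis with retention so that iodine is cis to C2 (this fixes the Z ring alkene).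

**Step 5**
Reactants: 9 (3S,5R,6Z)-8-[(tert-butyldimethylsilyl)oxy]-7-iodo-1,1-dimethoxy-3-methyloct-6-ene-3,5-diol
Product: 10 (3S,5R,6Z)-5,8-bis[(tert-butyldimethylsilyl)oxy]-7-iodo-1,1-dimethoxy-3-methyloct-6-en-3-ol
Conditions: TBSCl, imidazole, DMF, 0 °C to rt
Reagents that add atoms: tert-butyldimethylsilyl chloride, CC(C)(C)[Si](C)(C)Cl
Why: Standard silylation that takes the secondary allylic C2 hydroxyl and leaves the tertiary C10 hydroxyl free.

**Step 6**
Reactants: 10 (3S,5R,6Z)-5,8-bis[(tert-butyldimethylsilyl)oxy]-7-iodo-1,1-dimethoxy-3-methyloct-6-en-3-ol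
Product: 11 (2Z,4R,6S)-4-[(tert-butyldimethylsilyl)oxy]-2-{[(tert-butyldimethylsilyl)oxy]methyl}-6-hydroxy-8,8-dimethoxy-6-methyloct-2-enal
Conditions: Pd(PPh3)4 (5 mol %), CO (3 atm), Bu3SnH (slow addition), THF, 50 °C
Reagents that add atoms: carbon monoxide, [C-]#[O+]
Why: Palladium-catalysed reductive carbonylation (Stille formylation) of an alkenyl iodide, in which oxidative addition, CO insertion and hydride transfer from tin proceed with retention so the new aldehyde carbon (C5) is cis to C2.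

**Step 7**
Reactants: 11 (2Z,4R,6S)-4-[(tert-butyldimethylsilyl)oxy]-2-{[(tert-butyldimethylsilyl)oxy]methyl}-6-hydroxy-8,8-dimethoxy-6-methyloct-2-enal; 12 3-(methoxymethoxy)prop-1-ene
Product: 14 (3S,5R,6Z,8S,9S)-5-[(tert-butyldimethylsilyl)oxy]-7-{[(tert-butyldimethylsilyl)oxy]methyl}-1,1-dimethoxy-9-(methoxymethoxy)-3-methylundeca-6,10-diene-3,8-diol, via alkoxyallylborane 13 (not isolated)
Conditions: 12, s-BuLi, THF, −78 °C; (+)-Ipc2BOMe (from (−)-α-pinene); BF3·OEt2; 11, −78 °C; NaOH, H2O2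
Reagents that add atoms: none
Why: Brown asymmetric alkoxyallylboration, in which the (Z)-γ-alkoxyallylborane reacts through a chair transition state to give the syn 1,2-diol monoether and the (+)-Ipc ligands select the Re face of the aldehyde, setting C5 (S) and C6 (S) together.

**Step 8**
Reactants: 14 (3S,5R,6Z,8S,9S)-5-[(tert-butyldimethylsilyl)oxy]-7-{[(tert-butyldimethylsilyl)oxy]methyl}-1,1-dimethoxy-9-(methoxymethoxy)-3-methylundeca-6,10-diene-3,8-diol
Product: 15 (3S,5R,6Z,8S,9S)-5-[(tert-butyldimethylsilyl)oxy]-7-(hydroxymethyl)-1,1-dimethoxy-9-(methoxymethoxy)-3-methylundeca-6,10-diene-3,8-diol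
Conditions: HF·pyridine, pyridine, THF, 0 °C
Reagents that add atoms: none
Why: Selective desilylation, because the primary allylic silyl ether at C15 is cleaved much faster than the secondary one at C2 under buffered HF·pyridine while the acetal and MOM ether are untouched.

**Step 9**
Reactants: 15 (3S,5R,6Z,8S,9S)-5-[(tert-butyldimethylsilyl)oxy]-7-(hydroxymethyl)-1,1-dimethoxy-9-(methoxymethoxy)-3-methylundeca-6,10-diene-3,8-diol
Product: 16 (3S,5R,6Z,8S,9S)-8-acetoxy-7-(acetoxymethyl)-5-[(tert-butyldimethylsilyl)oxy]-1,1-dimethoxy-9-(methoxymethoxy)-3-methylundeca-6,10-dien-3-ol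
Conditions: Ac2O (2.5 equiv), pyridine, DMAP (5 mol %), CH2Cl2, 0 °C
Reagents that add atoms: acetic anhydride, CC(=O)OC(C)=O
Why: Acetylation of the primary C15 and secondary C5 hydroxyls installs both target acetates at once while the tertiary C10 hydroxyl does not react at 0 °C.

**Step 10**
Reactants: 16 (3S,5R,6Z,8S,9S)-8-acetoxy-7-(acetoxymethyl)-5-[(tert-butyldimethylsilyl)oxy]-1,1-dimethoxy-9-(methoxymethoxy)-3-methylundeca-6,10-dien-3-ol
Product: 17 (3S,5R,6Z,8S,9S)-8-acetoxy-7-(acetoxymethyl)-5-[(tert-butyldimethylsilyl)oxy]-3,9-dihydroxy-3-methylundeca-6,10-dienal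
Conditions: Me2BBr (4 equiv), CH2Cl2, −78 °C; aq. NaHCO3/THF
Reagents that add atoms: water, O
Why: Guindon cleavage with Me2BBr, which at −78 °C removes the MOM ether at C6 and converts the dimethyl acetal into the C8 aldehyde in one operation while silyl ether and acetates survive (the neutral cold work-up limits acetyl migration from C5 to C6).

**Step 11**
Reactants: 17 (3S,5R,6Z,8S,9S)-8-acetoxy-7-(acetoxymethyl)-5-[(tert-butyldimethylsilyl)oxy]-3,9-dihydroxy-3-methylundeca-6,10-dienal; 18 2-(bromomethyl)prop-2-enoic acid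
Product: 19 (3S,4S,5Z,7R,9S)-4-acetoxy-5-(acetoxymethyl)-7-[(tert-butyldimethylsilyl)oxy]-9-hydroxy-9-methyl-11-oxoundeca-1,5-dien-3-yl 2-(bromomethyl)prop-2-enoate
Conditions: 18, N,N'-diisopropylcarbodiimide, DMAP (5 mol %), CH2Cl2, −20 to 0 °C
Reagents that add atoms: none
Why: Steglich esterification of the only free secondary hydroxyl (C6), with the tertiary C10 hydroxyl and the aldehyde as spectators and DMAP kept low to spare the allylic bromide.

**Step 12**
Reactants: 19 (3S,4S,5Z,7R,9S)-4-acetoxy-5-(acetoxymethyl)-7-[(tert-butyldimethylsilyl)oxy]-9-hydroxy-9-methyl-11-oxoundeca-1,5-dien-3-yl 2-(bromomethyl)prop-2-enoate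
Product: 20 (1S,2Z,4R,6S)-2-(acetoxymethyl)-1-[(2S)-4-(bromomethyl)-5-oxo-2,5-dihydrofuran-2-yl]-4-[(tert-butyldimethylsilyl)oxy]-6-hydroxy-6-methyl-8-oxooct-2-en-1-yl acetate
Conditions: second-generation Grubbs catalyst (10 mol %), CH2Cl2, 40 °C, 5 mM
Reagents that add atoms: none
Why: Ring-closing metathesis between the C7 vinyl group and the 2-substituted acrylate gives the five-membered butenolide with loss of ethene, the trisubstituted C3=C4 alkene being too hindered to take part.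

**Step 13**
Reactants: 20 (1S,2Z,4R,6S)-2-(acetoxymethyl)-1-[(2S)-4-(bromomethyl)-5-oxo-2,5-dihydrofuran-2-yl]-4-[(tert-butyldimethylsilyl)oxy]-6-hydroxy-6-methyl-8-oxooct-2-en-1-yl acetate
Product: 22 (3aR,4S,6R,8R,9Z,11S,11aS)-11-acetoxy-10-(acetoxymethyl)-8-[(tert-butyldimethylsilyl)oxy]-4,6-dihydroxy-6-methyl-3-methylidene-3a,4,5,6,7,8,11,11a-octahydrocyclodeca[b]furan-2(3H)-one, via allylchromium dichloride 21 (not isolated)
Conditions: CrCl2 (10 equiv), THF, 25 °C, 2 mM (slow addition of 20); aq. NH4Cl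
Reagents that add atoms: none
Why: Intramolecular Nozaki–Hiyama–Kishi-type allylation, in which two CrCl2 reduce the allylic bromide to an allylchromium that is a homoenolate (β-acyl anion) equivalent, so C7 (normally an acceptor carbon) attacks the acceptor C8 aldehyde carbon on the butenolide face anti to the C5 side chain (7R, trans lactone) through a chair transition state with C9 equatorial (8S), closing the ten-membered ring and forming the α-methylene lactone in one step.

**Step 14**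
Reactants: 23 but-2-yn-1-ol
Product: 25 (2Z)-2-iodobut-2-en-1-ol, via alkenylaluminate 24 (not isolated)
Conditions: LiAlH4, AlCl3 (60:1), THF, reflux; I2, −78 °C; aq. potassium sodium tartrate
Reagents that add atoms: iodine, II
Why: Corey trans-hydroalumination of a propargylic alcohol, where the LiAlH4/AlCl3 variant places aluminium on C2 trans to the delivered hydride and iodinolysis with retention gives iodine cis to the methyl group.

**Step 15**
Reactants: 25 (2Z)-2-iodobut-2-en-1-ol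
Product: 27 (2Z)-2-(hydroxymethyl)but-2-enoic acid, via dilithio derivative 26 (not isolated)
Conditions: n-BuLi (1 equiv) then t-BuLi (2 equiv), Et2O, −78 °C; CO2; aq. HCl
Reagents that add atoms: carbon dioxide, O=C=O
Why: Iodine–lithium exchange on the lithium alkoxide and carboxylation of the configurationally stable alkenyllithium proceed with retention, so the carboxyl group is cis to the methyl group (Z).

**Step 16**
Reactants: 27 (2Z)-2-(hydroxymethyl)but-2-enoic acid
Product: 28 (2Z)-2-(acetoxymethyl)but-2-enoic acid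
Conditions: Ac2O, pyridine, 0 °C to rt; aq. HCl
Reagents that add atoms: acetic anhydride, CC(=O)OC(C)=O
Why: O-acetylation of the primary alcohol, with any mixed anhydride at the carboxyl group hydrolysed in the aqueous work-up.

**Step 17**
Reactants: 22 (3aR,4S,6R,8R,9Z,11S,11aS)-11-acetoxy-10-(acetoxymethyl)-8-[(tert-butyldimethylsilyl)oxy]-4,6-dihydroxy-6-methyl-3-methylidene-3a,4,5,6,7,8,11,11a-octahydrocyclodeca[b]furan-2(3H)-one; 28 (2Z)-2-(acetoxymethyl)but-2-enoic acid
Product: 29 (3aR,4R,6R,8R,9Z,11S,11aS)-11-acetoxy-10-(acetoxymethyl)-8-[(tert-butyldimethylsilyl)oxy]-6-hydroxy-6-methyl-3-methylidene-2-oxo-2,3,3a,4,5,6,7,8,11,11a-decahydrocyclodeca[b]furan-4-yl (2Z)-2-(acetoxymethyl)but-2-enoate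
Conditions: 28, PPh3, DIAD, toluene, 0 °C to rt
Reagents that add atoms: none
Why: Mitsunobu esterification, in which the C8 hydroxyl is activated as an oxyphosphonium and displaced by the carboxylate with inversion (8S to 8R); the carboxylate nucleophile also avoids Z to E isomerisation of the acid and the tertiary C10 hydroxyl is inert.

**Step 18**
Reactants: 29 (3aR,4R,6R,8R,9Z,11S,11aS)-11-acetoxy-10-(acetoxymethyl)-8-[(tert-butyldimethylsilyl)oxy]-6-hydroxy-6-methyl-3-methylidene-2-oxo-2,3,3a,4,5,6,7,8,11,11a-decahydrocyclodeca[b]furan-4-yl (2Z)-2-(acetoxymethyl)but-2-enoate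
Product: 30 (3aR,4R,6S,8R,9Z,11S,11aS)-11-acetoxy-10-(acetoxymethyl)-6,8-dihydroxy-6-methyl-3-methylidene-2-oxo-2,3,3a,4,5,6,7,8,11,11a-decahydrocyclodeca[b]furan-4-yl (2Z)-2-(acetoxymethyl)but-2-enoate
Conditions: HF·pyridine, THF, 0 °C to rt
Reagents that add atoms: none
Why: Fluoride-mediated cleavage of the last silyl ether (C2) under mildly acidic conditions that leave the three acetates, the enoate and the α-methylene lactone intact.

**Compound list**
1 | tert-butyldimethyl(prop-2-yn-1-yloxy)silane | C#CCO[Si](C)(C)C(C)(C)C | starting material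
2 | lithium acetylide of 1 | [Li]C#CCO[Si](C)(C)C(C)(C)C | intermediate
3 | 4-[(tert-butyldimethylsilyl)oxy]but-2-ynal | O=CC#CCO[Si](C)(C)C(C)(C)C | intermediate
4 | 4,4-dimethoxybutan-2-one | CC(=O)CC(OC)OC | starting material
5 | bis[(−)-isopinocampheyl]boron enolate of 4 (methyl-side enol borinate) | C=C(CC(OC)OC)OB([C@@H]1C[C@@H]2C[C@H]([C@H]1C)C2(C)C)[C@@H]1C[C@@H]2C[C@H]([C@H]1C)C2(C)C | intermediate
6 | (5R)-8-[(tert-butyldimethylsilyl)oxy]-5-hydroxy-1,1-dimethoxyoct-6-yn-3-one | COC(OC)CC(=O)C[C@@H](O)C#CCO[Si](C)(C)C(C)(C)C | intermediate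
7 | (3S,5R)-8-[(tert-butyldimethylsilyl)oxy]-1,1-dimethoxy-3-methyloct-6-yne-3,5-diol | COC(OC)C[C@@](C)(O)C[C@@H](O)C#CCO[Si](C)(C)C(C)(C)C | intermediate
8 | cyclic alkenylaluminate from 7 (aluminium on C4, bound to the C2 oxygen; shown in its simplest form) | COC(OC)C[C@@](C)(O)C[C@@H]1C=C(CO[Si](C)(C)C(C)(C)C)[Al-](OCCOC)(OCCOC)O1.[Na+] | intermediate
9 | (3S,5R,6Z)-8-[(tert-butyldimethylsilyl)oxy]-7-iodo-1,1-dimethoxy-3-methyloct-6-ene-3,5-diol | COC(OC)C[C@@](C)(O)C[C@@H](O)/C=C(/CO[Si](C)(C)C(C)(C)C)I | intermediate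
10 | (3S,5R,6Z)-5,8-bis[(tert-butyldimethylsilyl)oxy]-7-iodo-1,1-dimethoxy-3-methyloct-6-en-3-ol | COC(OC)C[C@@](C)(O)C[C@@H](O[Si](C)(C)C(C)(C)C)/C=C(/CO[Si](C)(C)C(C)(C)C)I | intermediate
11 | (2Z,4R,6S)-4-[(tert-butyldimethylsilyl)oxy]-2-{[(tert-butyldimethylsilyl)oxy]methyl}-6-hydroxy-8,8-dimethoxy-6-methyloct-2-enal | COC(OC)C[C@@](C)(O)C[C@@H](O[Si](C)(C)C(C)(C)C)/C=C(/CO[Si](C)(C)C(C)(C)C)C=O | intermediate
12 | 3-(methoxymethoxy)prop-1-ene | C=CCOCOC | starting material
13 | [(2Z)-3-(methoxymethoxy)prop-2-en-1-yl]bis[(+)-isopinocampheyl]borane | COCO/C=C\CB([C@H]1C[C@H]2C[C@@H]([C@@H]1C)C2(C)C)[C@H]1C[C@H]2C[C@@H]([C@@H]1C)C2(C)C | intermediate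
14 | (3S,5R,6Z,8S,9S)-5-[(tert-butyldimethylsilyl)oxy]-7-{[(tert-butyldimethylsilyl)oxy]methyl}-1,1-dimethoxy-9-(methoxymethoxy)-3-methylundeca-6,10-diene-3,8-diol | COC(OC)C[C@@](C)(O)C[C@@H](O[Si](C)(C)C(C)(C)C)/C=C(/CO[Si](C)(C)C(C)(C)C)[C@H](O)[C@@H](OCOC)C=C | intermediate
15 | (3S,5R,6Z,8S,9S)-5-[(tert-butyldimethylsilyl)oxy]-7-(hydroxymethyl)-1,1-dimethoxy-9-(methoxymethoxy)-3-methylundeca-6,10-diene-3,8-diol | COC(OC)C[C@@](C)(O)C[C@@H](O[Si](C)(C)C(C)(C)C)/C=C(/CO)[C@H](O)[C@@H](OCOC)C=C | intermediate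
16 | (3S,5R,6Z,8S,9S)-8-acetoxy-7-(acetoxymethyl)-5-[(tert-butyldimethylsilyl)oxy]-1,1-dimethoxy-9-(methoxymethoxy)-3-methylundeca-6,10-dien-3-ol | COC(OC)C[C@@](C)(O)C[C@@H](O[Si](C)(C)C(C)(C)C)/C=C(/COC(C)=O)[C@H](OC(C)=O)[C@@H](OCOC)C=C | intermediate
17 | (3S,5R,6Z,8S,9S)-8-acetoxy-7-(acetoxymethyl)-5-[(tert-butyldimethylsilyl)oxy]-3,9-dihydroxy-3-methylundeca-6,10-dienal | O=CC[C@@](C)(O)C[C@@H](O[Si](C)(C)C(C)(C)C)/C=C(/COC(C)=O)[C@H](OC(C)=O)[C@@H](O)C=C | intermediate
18 | 2-(bromomethyl)prop-2-enoic acid | C=C(CBr)C(=O)O | starting material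
19 | (3S,4S,5Z,7R,9S)-4-acetoxy-5-(acetoxymethyl)-7-[(tert-butyldimethylsilyl)oxy]-9-hydroxy-9-methyl-11-oxoundeca-1,5-dien-3-yl 2-(bromomethyl)prop-2-enoate | O=CC[C@@](C)(O)C[C@@H](O[Si](C)(C)C(C)(C)C)/C=C(/COC(C)=O)[C@H](OC(C)=O)[C@@H](OC(=O)C(=C)CBr)C=C | intermediate
20 | (1S,2Z,4R,6S)-2-(acetoxymethyl)-1-[(2S)-4-(bromomethyl)-5-oxo-2,5-dihydrofuran-2-yl]-4-[(tert-butyldimethylsilyl)oxy]-6-hydroxy-6-methyl-8-oxooct-2-en-1-yl acetate | O=CC[C@@](C)(O)C[C@@H](O[Si](C)(C)C(C)(C)C)/C=C(/COC(C)=O)[C@H](OC(C)=O)[C@H]1OC(=O)C(CBr)=C1 | intermediate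
21 | allylchromium dichloride from 20 (trivalent chromium on the former bromomethyl carbon) | O=CC[C@@](C)(O)C[C@@H](O[Si](C)(C)C(C)(C)C)/C=C(/COC(C)=O)[C@H](OC(C)=O)[C@H]1OC(=O)C(C[Cr](Cl)Cl)=C1 | intermediate
22 | (3aR,4S,6R,8R,9Z,11S,11aS)-11-acetoxy-10-(acetoxymethyl)-8-[(tert-butyldimethylsilyl)oxy]-4,6-dihydroxy-6-methyl-3-methylidene-3a,4,5,6,7,8,11,11a-octahydrocyclodeca[b]furan-2(3H)-one | C=C1C(=O)O[C@H]2[C@H]1[C@@H](O)C[C@@](C)(O)C[C@@H](O[Si](C)(C)C(C)(C)C)/C=C(/COC(C)=O)[C@@H]2OC(C)=O | intermediate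
23 | but-2-yn-1-ol | CC#CCO | starting material
24 | alkenylaluminate from 23 (aluminium on C2; shown in its simplest form) | [Li+].C/C=C(/CO1)[AlH2-]1 | intermediate
25 | (2Z)-2-iodobut-2-en-1-ol | C/C=C(/CO)I | intermediate
26 | dilithio derivative of 25 (lithium alkoxide, C2 alkenyllithium) | C/C=C(/CO[Li])[Li] | intermediate
27 | (2Z)-2-(hydroxymethyl)but-2-enoic acid | C/C=C(/CO)C(=O)O | intermediate
28 | (2Z)-2-(acetoxymethyl)but-2-enoic acid | C/C=C(/COC(C)=O)C(=O)O | intermediate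
29 | (3aR,4R,6R,8R,9Z,11S,11aS)-11-acetoxy-10-(acetoxymethyl)-8-[(tert-butyldimethylsilyl)oxy]-6-hydroxy-6-methyl-3-methylidene-2-oxo-2,3,3a,4,5,6,7,8,11,11a-decahydrocyclodeca[b]furan-4-yl (2Z)-2-(acetoxymethyl)but-2-enoate | C=C1C(=O)O[C@H]2[C@H]1[C@H](OC(=O)/C(=C\C)COC(C)=O)C[C@@](C)(O)C[C@@H](O[Si](C)(C)C(C)(C)C)/C=C(/COC(C)=O)[C@@H]2OC(C)=O | intermediate
30 | (3aR,4R,6S,8R,9Z,11S,11aS)-11-acetoxy-10-(acetoxymethyl)-6,8-dihydroxy-6-methyl-3-methylidene-2-oxo-2,3,3a,4,5,6,7,8,11,11a-decahydrocyclodeca[b]furan-4-yl (2Z)-2-(acetoxymethyl)but-2-enoate | C=C1C(=O)O[C@H]2[C@H]1[C@H](OC(=O)/C(=C\C)COC(C)=O)C[C@@](C)(O)C[C@@H](O)/C=C(/COC(C)=O)[C@@H]2OC(C)=O | target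

**Totals**
Total step count: 18 (15 in the main line, 3 for acid 28).
Longest linear sequence: 15 steps (1 to 30 through steps 1–13, 17 and 18).

**Steps most likely to fail, with fallbacks**

The first is the ring closure of step 13. The allylchromium may open the lactone by β-elimination, oligomerise, or add with a different facial sense; the C8 configuration in particular rests on the chair model and is not secured by direct precedent. The fallback sets out from 20. Stannylation with Me3SnSnMe3 and Pd(PPh3)4 gives the allylstannane F4. BF3·OEt2 at −78 °C under high dilution then closes the ring by Lewis-acid allyl transfer through an open transition state (no organochromium, syn-selective), giving the (8R)-alcohol F5. Esterification of the (8R)-alcohol F5 with 28 with retention (2,4,6-trichlorobenzoyl chloride, Et3N, DMAP) comes back to the route at 29. The same retentive esterification is used if step 13 itself delivers the 8R epimer.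

The second is the Mitsunobu inversion of step 17 at the hindered C8 carbinol, where elimination toward C7 or C9 or no reaction are the likely failures. The fallback sets out from 22. ClCH2SO2Cl and pyridine give the isolable C8 chloromethanesulfonate F6. This is displaced in a separate step with the caesium salt of 28 (Cs2CO3, 18-crown-6, toluene, 60 °C) with inversion, coming back to the route at 29.

The third is the reductive carbonylation of step 6, where the free Z-enal 11 may drift to the E isomer or the iodide may simply be reduced. The fallback sets out from 9. Pd(PPh3)4, CO and Et3N close the C2 hydroxyl onto the acylpalladium to give the butenolide F1, so the alkene geometry is held in a ring. i-Bu2AlH at −78 °C gives the lactol F2. Alkoxyallylboration of the ring-opened form with 13 gives the triol F3. TBSCl and imidazole at −20 °C silylate the less hindered C2 hydroxyl, coming back to the route at 14.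

**Further compounds**
F1 | step 6 | (5R)-3-{[(tert-butyldimethylsilyl)oxy]methyl}-5-[(2S)-2-hydroxy-4,4-dimethoxy-2-methylbutyl]furan-2(5H)-one | COC(OC)C[C@@](C)(O)C[C@H]1OC(=O)C(CO[Si](C)(C)C(C)(C)C)=C1
F2 | step 6 | (5R)-3-{[(tert-butyldimethylsilyl)oxy]methyl}-5-[(2S)-2-hydroxy-4,4-dimethoxy-2-methylbutyl]-2,5-dihydrofuran-2-ol (anomer mixture) | COC(OC)C[C@@](C)(O)C[C@H]1OC(O)C(CO[Si](C)(C)C(C)(C)C)=C1
F3 | step 6 | (3S,5R,6Z,8S,9S)-7-{[(tert-butyldimethylsilyl)oxy]methyl}-1,1-dimethoxy-9-(methoxymethoxy)-3-methylundeca-6,10-diene-3,5,8-triol | COC(OC)C[C@@](C)(O)C[C@@H](O)/C=C(/CO[Si](C)(C)C(C)(C)C)[C@H](O)[C@@H](OCOC)C=C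
F4 | step 13 | (1S,2Z,4R,6S)-2-(acetoxymethyl)-4-[(tert-butyldimethylsilyl)oxy]-6-hydroxy-6-methyl-8-oxo-1-{(2S)-5-oxo-4-[(trimethylstannyl)methyl]-2,5-dihydrofuran-2-yl}oct-2-en-1-yl acetate | O=CC[C@@](C)(O)C[C@@H](O[Si](C)(C)C(C)(C)C)/C=C(/COC(C)=O)[C@H](OC(C)=O)[C@H]1OC(=O)C(C[Sn](C)(C)C)=C1
F5 | step 13 | (3aR,4R,6R,8R,9Z,11S,11aS)-11-acetoxy-10-(acetoxymethyl)-8-[(tert-butyldimethylsilyl)oxy]-4,6-dihydroxy-6-methyl-3-methylidene-3a,4,5,6,7,8,11,11a-octahydrocyclodeca[b]furan-2(3H)-one | C=C1C(=O)O[C@H]2[C@H]1[C@H](O)C[C@@](C)(O)C[C@@H](O[Si](C)(C)C(C)(C)C)/C=C(/COC(C)=O)[C@@H]2OC(C)=O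
F6 | step 17 | (3aS,4S,6S,8R,9Z,11S,11aS)-11-acetoxy-10-(acetoxymethyl)-8-[(tert-butyldimethylsilyl)oxy]-6-hydroxy-6-methyl-3-methylidene-2-oxo-2,3,3a,4,5,6,7,8,11,11a-decahydrocyclodeca[b]furan-4-yl chloromethanesulfonate | C=C1C(=O)O[C@H]2[C@H]1[C@@H](OS(=O)(=O)CCl)C[C@@](C)(O)C[C@@H](O[Si](C)(C)C(C)(C)C)/C=C(/COC(C)=O)[C@@H]2OC(C)=O
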